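You cannot count the 1.30 equiv of solid reagent as that much target, since the partner it releases also decomposes, at 0.024 min⁻¹, with no substrate involved. Before you spend material on a next run, you want to know which change pays.

solid substrate 1.0 M; solid reagent 1.30 equiv; time 3.0 h

- birch: doubling the dissolution coefficient of step 3, all else as stated
- cedar: doubling the dissolution coefficient of step 4, all else as stated
- maple: doubling the dissolution coefficient of step 1, all else as stated
- oak: doubling the solubility in step 1, all else as stated

- the target and solid product together standing at 3.0 h, as a percentage of the solid substrate charged
- the change that raises the amount of target and solid product together at 3.0 h, in percent of the solid substrate charged most ("none" if none brings more than 2 percentage points) (birch / cedar / maple / oak / none)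
- amount of target and solid product together at 3.0 h, in percent of the solid substrate charged, after maple

    solid substrate ⇌ dissolved substrate, rate k1*(cs1 - [dissolved substrate]) while solid is left; crystals form when [dissolved substrate] > cs1 (cs1 = 0.44 M, k1 = 0.36 min⁻¹)
    dissolved substrate + partner → target (k2 = 0.054 L mol⁻¹ min⁻¹)
    solid product ⇌ target, rate k3*(cs3 - [target]) while solid is left; crystals form when [target] > cs3 (cs3 = 48 mM, k3 = 0.56 min⁻¹)
    solid reagent ⇌ partner, rate k4*(cs4 - [partner]) while solid is left; crystals form when [partner] > cs4 (cs4 = 0.35 M, k4 = 0.066 min⁻¹)
    partner → decomposed reagent (k5 = 0.024 min⁻¹)

Solid substrate dissolves up to 0.44 M, solid reagent feeds partner, the two dissolved species couple at 0.054 L mol⁻¹ min⁻¹, and target crystallises as solid product, which is counted with it.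

Take the dissolution of solid substrate as settled: its coefficient 0.36 min⁻¹ stands far above the 0.0189 min⁻¹ that coupling draws even at the partner's solubility. So while solid substrate lasts, [dissolved substrate] stays near 0.44 M, and partner has two pseudo-first-order exits. One concentration compares them, the break-even concentration of dissolved substrate, at which coupling and decomposition take equal shares of partner:

K = k5/k2 = 0.444 M

share = [dissolved substrate] / ([dissolved substrate] + K) = 49.7%

So about half of the partner reaches target. Partner should hold near 0.203 M, which delivers the charge in about 2.23 h, less than the 3.0 h allowed. I therefore reckon:

yield = share × equivalents = 64.7%

This runs a little high, since the solid substrate holds out for 0.560 M of coupling, less than the reckoned yield, and [dissolved substrate] then falls. Doubling k1, k3 or k4 leaves K and the saturation level as they were, so maple stays at 64.7%. Doubling the solubility raises the share to 66.5%, though solid then lasts for 0.120 M of coupling, so its figure is a ceiling. The run I would make is oak.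

The forecast gave 62%, 63% after maple and oak as the best change, holding that “roughly half of the reagent is lost to decomposition”.

The flask gives 62.6%, and 63.1% after maple, with oak the best change at a gain of 9.1 percentage points; [dissolved substrate] stood at 97.0% of saturation after 1.50 h.

Now charge 0.25 M of solid substrate at the same equivalents. In that flask [dissolved substrate] ends at 0.151 M, so its mean is about 0.200 M, below K. The share is then 31.1%, and times the equivalents it gives 40.4%. That flask stood at 39.6%.

The constants are those of an exercise; the run is a simulation.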